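**Retrosynthetic overview**
The target is opened at its two gallate esters and at the interflavan bond C4(upper)–C6(lower): a Friedel–Crafts union of a 6,8-dibromo-4β-alkoxy epicatechin electrophile (from (−)-epicatechin) with an 8-bromo lower flavan-3-ol whose only free ring-A position is C6.
The lower unit is not taken from the chiral pool. Its ring C is made by formal insertion of an aryne equivalent (a 2-fluoroaryllithium) into the O–CH2 bond of a cis-2-aryl-3-alkoxyoxetane: oxetane opening forms C4–C4a, SNAr at the C–F carbon forms O1–C8a.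
Enabling feature: O1–C2–C3–C4 of ring C is a four-atom chain that can be stored, with both stereocentres, as an oxetane. In ring A, C8a (the carbon that carries O1) is meta to both phenolic oxygens (C5–O, C7–O) and C4a lies between C8a and C5–O, so a 3,5-dialkoxyfluorobenzene is metalated at C4a and substituted at C8a. The second bromine of the symmetric dibromide ends at C8 and blocks it.
Ring order: upper rings A, B and C come preformed; oxetane (four-membered) → ring C of the lower unit on a preformed ring A (key step) → interflavan bond → esters → global hydrogenolysis.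

Key step: step 8

Remark: the C3 oxygen of the lower unit is carried through the key step as a methoxymethyl ether, on the assumption that this acetal survives BF3·OEt2 at −78 °C for the short activation period. The target is read as upper unit (2R,3R,4S), lower unit (2R,3R).

**Step 1**
Reactants: 1 1,3,5-trifluorobenzene
Product: 2 1,3-bis(benzyloxy)-5-fluorobenzene
Conditions: BnOH (2.1 equiv), NaH (2.2 equiv), NMP, 0 → 80 °C
Reagents that add atoms: benzyl alcohol, OCc1ccccc1
Why: Twofold SNAr (addition–elimination) of benzyl oxide on a fluoroarene whose fluorines activate one another from the meta positions, the third substitution being slowest because the ring is then electron-rich.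

**Step 2**
Reactants: 2 1,3-bis(benzyloxy)-5-fluorobenzene
Product: 3 1,5-bis(benzyloxy)-2,4-dibromo-3-fluorobenzene
Conditions: NBS (2.05 equiv), MeCN, 0 °C → rt
Reagents that add atoms: N-bromosuccinimide, O=C1CCC(=O)N1Br
Why: Electrophilic aromatic bromination should go para to each benzyloxy group, to the two equivalent positions that flank fluorine, as 1,3-dialkoxybenzenes give 4,6-dibromides, while the hindered position between the two ethers stays free.

**Step 3**
Reactants: 4 allyl alcohol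
Product: 5 3-(methoxymethoxy)prop-1-ene
Conditions: MOMCl, i-Pr2NEt, CH2Cl2, 0 °C → rt
Reagents that add atoms: chloromethyl methyl ether, COCCl
Why: Standard O-alkylation of an alcohol with a chloromethyl ether (acetal protection).

**Step 4**
Reactants: 5 3-(methoxymethoxy)prop-1-ene; 6 3,4-bis(benzyloxy)benzaldehyde
Product: 11 (1R,2R)-1-[3,4-bis(benzyloxy)phenyl]-2-(methoxymethoxy)but-3-en-1-ol, via allyllithium 7 (not isolated), via lithium borate 8 (not isolated), via allylborane 9 (not isolated), via borinate ester 10 (not isolated)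
Conditions: s-BuLi, THF, −78 °C; (−)-B-methoxydiisopinocampheylborane; BF3·OEt2; 6, −78 °C; then NaOH, H2O2, 0 °C → rt
Reagents that add atoms: none
Why: Asymmetric (Z)-γ-alkoxyallylboration (Brown-type allylboration): the (Z)-allylborane adds to the aldehyde through a closed chair (Zimmerman–Traxler) transition state, which sets the syn relation, and the isopinocampheyl groups derived from (+)-α-pinene select the aldehyde face expected to give the (1R,2R) isomer.

**Step 5**
Reactants: 11 (1R,2R)-1-[3,4-bis(benzyloxy)phenyl]-2-(methoxymethoxy)but-3-en-1-ol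
Product: 13 (1R,2R)-1-[3,4-bis(benzyloxy)phenyl]-2-(methoxymethoxy)propane-1,3-diol, via ozonide 12 (not isolated)
Conditions: O3, CH2Cl2, −78 °C (Sudan Red 7B indicator); then NaBH4, MeOH, −78 → 0 °C
Reagents that add atoms: ozone, [O-][O+]=O
Why: Ozonolysis of the terminal alkene with reductive work-up shortens the chain to the primary alcohol without touching the two stereocentres, the alkene reacting far faster with ozone than the aryl ethers.

**Step 6**
Reactants: 13 (1R,2R)-1-[3,4-bis(benzyloxy)phenyl]-2-(methoxymethoxy)propane-1,3-diol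
Product: 14 (2R,3R)-3-[3,4-bis(benzyloxy)phenyl]-3-hydroxy-2-(methoxymethoxy)propyl 4-methylbenzenesulfonate
Conditions: TsCl (1.05 equiv), pyridine, CH2Cl2, 0 °C
Reagents that add atoms: 4-toluenesulfonyl chloride, Cc1ccc(cc1)S(Cl)(=O)=O
Why: Sulfonylation is selective for the primary over the hindered secondary benzylic hydroxyl.

**Step 7**
Reactants: 14 (2R,3R)-3-[3,4-bis(benzyloxy)phenyl]-3-hydroxy-2-(methoxymethoxy)propyl 4-methylbenzenesulfonate
Product: 15 (2R,3R)-2-[3,4-bis(benzyloxy)phenyl]-3-(methoxymethoxy)oxetane (2,3-cis)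
Conditions: NaH, THF, 0 °C → rt
Reagents that add atoms: none
Why: Intramolecular Williamson etherification (4-exo-tet): the benzylic alkoxide displaces the primary tosylate, so no bond at either stereocentre is broken and the syn diol derivative should give the 2,3-cis oxetane.

**Step 8**
Reactants: 3 1,5-bis(benzyloxy)-2,4-dibromo-3-fluorobenzene; 15 (2R,3R)-2-[3,4-bis(benzyloxy)phenyl]-3-(methoxymethoxy)oxetane
Product: 18 (2R,3R)-5,7-bis(benzyloxy)-2-[3,4-bis(benzyloxy)phenyl]-8-bromo-3-(methoxymethoxy)chromane, via aryllithium 16 (not isolated), via lithium alkoxide 17 (not isolated)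
Conditions: 3, t-BuLi (2 equiv), THF, −78 °C; 15, then BF3·OEt2, −78 °C; then KOt-Bu, DMPU, −78 → 60 °C
Reagents that add atoms: none
Why: Proposed new method: bromine–lithium exchange on the symmetric dibromide 3 gives the 2-fluoroaryllithium 16, which opens the BF3-activated oxetane 15 by SN2 attack at its unsubstituted CH2 (forming C4–C4a) and releases the C2 oxygen as alkoxide 17; once KOt-Bu has taken up the boron, this alkoxide displaces the neighbouring fluoride by addition–elimination (forming O1–C8a), so that the fluoroaryllithium acts as an aryne equivalent inserting into the O–CH2 bond of the oxetane. The closest known reaction types are the BF3-promoted opening of oxetanes and epoxides by aryllithiums and the intramolecular SNAr etherification of 3,5-dialkoxyfluorobenzenes used to close ring C of flavan-3-ols; their union in one flask on a 2-aryl-3-alkoxyoxetane is new. Ring C closes in a 6-exo mode at the fluorine-bearing carbon (Meisenheimer-type addition–elimination) while the four-membered ring is opened, a net four-to-six ring expansion. No stereocentre is created: C2 and C3 come from the cis-oxetane with retention, because the C2–O bond and all bonds at C3 stay intact, which secures the 2,3-cis (2R,3R) relation. The step needs attack at CH2 and not at the benzylic C2 of the oxetane (low temperature, steric bias and the inductive brake of the C3 methoxymethoxy group on benzylic ionization), closure by the C2 alkoxide only (the C3 oxygen is capped, so no five-membered ether can form) and displacement of fluoride and not bromide (fluorine is the SNAr leaving group, activated by two meta benzyloxy groups and the ortho bromine). The untouched second bromine ends at C8 and later blocks that position.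

**Step 9**
Reactants: 18 (2R,3R)-5,7-bis(benzyloxy)-2-[3,4-bis(benzyloxy)phenyl]-8-bromo-3-(methoxymethoxy)chromane
Product: 19 (2R,3R)-5,7-bis(benzyloxy)-2-[3,4-bis(benzyloxy)phenyl]-8-bromochroman-3-ol
Conditions: conc. HCl (cat.), MeOH/THF, 50 °C
Reagents that add atoms: none
Why: Acid-catalysed transacetalization removes the methoxymethyl group while benzyl ethers, the aryl bromide and the flavan stereocentres are stable to dilute methanolic acid.

**Step 10**
Reactants: 20 (−)-epicatechin
Product: 21 5,7,3',4'-tetra-O-benzyl-(−)-epicatechin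
Conditions: BnBr (4.4 equiv), K2CO3, DMF, 0 °C → rt
Reagents that add atoms: benzyl bromide, BrCc1ccccc1
Why: Williamson O-benzylation of the four phenols with the weak base K2CO3, which leaves the secondary alcohol free.

**Step 11**
Reactants: 21 5,7,3',4'-tetra-O-benzyl-(−)-epicatechin
Product: 22 (2R,3R,4S)-5,7-bis(benzyloxy)-2-[3,4-bis(benzyloxy)phenyl]-4-(2-ethoxyethoxy)chroman-3-ol (4β ether)
Conditions: DDQ (2 equiv), 2-ethoxyethanol, CH2Cl2, rt
Reagents that add atoms: 2-ethoxyethanol, CCOCCO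
Why: DDQ oxidation at the doubly activated benzylic C4 (hydride abstraction to a ring-A-stabilized cation) and capture by the alcohol from the face anti to the C3 hydroxyl should give the 4β ether, a known activation of benzylated flavan-3-ols.

**Step 12**
Reactants: 22 (2R,3R,4S)-5,7-bis(benzyloxy)-2-[3,4-bis(benzyloxy)phenyl]-4-(2-ethoxyethoxy)chroman-3-ol
Product: 23 (2R,3R,4S)-5,7-bis(benzyloxy)-2-[3,4-bis(benzyloxy)phenyl]-6,8-dibromo-4-(2-ethoxyethoxy)chroman-3-ol
Conditions: NBS (2.1 equiv), CH2Cl2, −20 → 0 °C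
Reagents that add atoms: N-bromosuccinimide, O=C1CCC(=O)N1Br
Why: Electrophilic bromination of the phloroglucinol-type ring A at its two free positions C8 and C6 blocks every nucleophilic site of the future electrophile.

**Step 13**
Reactants: 19 (2R,3R)-5,7-bis(benzyloxy)-2-[3,4-bis(benzyloxy)phenyl]-8-bromochroman-3-ol; 23 (2R,3R,4S)-5,7-bis(benzyloxy)-2-[3,4-bis(benzyloxy)phenyl]-6,8-dibromo-4-(2-ethoxyethoxy)chroman-3-ol
Product: 24 5,7,3',4'-tetra-O-benzyl-6,8-dibromo-(−)-epicatechin-(4β→6)-5,7,3',4'-tetra-O-benzyl-8-bromo-(−)-epicatechin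
Conditions: Me3SiOTf (0.3 equiv), CH2Cl2, −40 → 0 °C
Reagents that add atoms: none
Why: Lewis acid-mediated Friedel–Crafts coupling of a flavan-4-yl cation: ionization of the C4 ether gives the ring-A-stabilized cation, which can only be attacked by C6 of 19 (its C8 is brominated and 23 has no free ring-A position), and attack anti to the C3 oxygen of the 2,3-cis unit should set the 3,4-trans (4β) configuration.

**Step 14**
Reactants: 24 5,7,3',4'-tetra-O-benzyl-6,8-dibromo-(−)-epicatechin-(4β→6)-5,7,3',4'-tetra-O-benzyl-8-bromo-(−)-epicatechin; 25 3,4,5-tris(benzyloxy)benzoic acid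
Product: 26 3,3'-bis-O-[3,4,5-tris(benzyloxy)benzoyl] derivative of 24
Conditions: 25 (4 equiv), DCC, 4-(dimethylamino)pyridine, CH2Cl2, rt
Reagents that add atoms: none
Why: Steglich esterification of both secondary hydroxyls with the protected gallic acid, with no stereocentre touched.

**Step 15**
Reactants: 26 3,3'-bis-O-[3,4,5-tris(benzyloxy)benzoyl] derivative of 24
Product: 27 procyanidin B-5 3,3'-di-O-gallate
Conditions: H2 (1 atm), Pd(OH)2/C, Et3N, THF/MeOH, rt
Reagents that add atoms: none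
Why: Catalytic hydrogenolysis should cleave all fourteen benzyl ethers and, with base present, the three aryl C–Br bonds, while the esters, the interflavan bond and the benzylic C2–O1 bonds of the flavans persist.

**Compound list**
1 | 1,3,5-trifluorobenzene | Fc1cc(F)cc(F)c1 | starting material
2 | 1,3-bis(benzyloxy)-5-fluorobenzene | Fc1cc(OCc2ccccc2)cc(OCc2ccccc2)c1 | intermediate
3 | 1,5-bis(benzyloxy)-2,4-dibromo-3-fluorobenzene | Fc1c(Br)c(OCc2ccccc2)cc(OCc2ccccc2)c1Br | intermediate
4 | allyl alcohol | C=CCO | starting material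
5 | 3-(methoxymethoxy)prop-1-ene | C=CCOCOC | intermediate
6 | 3,4-bis(benzyloxy)benzaldehyde | O=Cc1ccc(OCc2ccccc2)c(OCc2ccccc2)c1 | starting material
7 | (Z)-3-(methoxymethoxy)prop-2-enyllithium | COCO/C=C\C[Li] | intermediate
8 | lithium [(Z)-3-(methoxymethoxy)prop-2-enyl](methoxy)bis(isopinocampheyl)borate, isopinocampheyl groups from (+)-α-pinene | [Li+].CO[B-](C/C=C\OCOC)([C@@H]1C[C@@H]2C[C@H]([C@H]1C)C2(C)C)[C@@H]1C[C@@H]2C[C@H]([C@H]1C)C2(C)C | intermediate
9 | [(Z)-3-(methoxymethoxy)prop-2-enyl]bis(isopinocampheyl)borane | COCO/C=C\CB([C@@H]1C[C@@H]2C[C@H]([C@H]1C)C2(C)C)[C@@H]1C[C@@H]2C[C@H]([C@H]1C)C2(C)C | intermediate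
10 | bis(isopinocampheyl)borinic ester of 11 | B([C@@H]1C[C@@H]2C[C@H]([C@H]1C)C2(C)C)([C@@H]1C[C@@H]2C[C@H]([C@H]1C)C2(C)C)O[C@@H]([C@@H](C=C)OCOC)c1ccc(OCc2ccccc2)c(OCc2ccccc2)c1 | intermediate
11 | (1R,2R)-1-[3,4-bis(benzyloxy)phenyl]-2-(methoxymethoxy)but-3-en-1-ol | O[C@@H]([C@@H](C=C)OCOC)c1ccc(OCc2ccccc2)c(OCc2ccccc2)c1 | intermediate
12 | ozonide (1,2,4-trioxolane) of 11, both epimers at the trioxolane carbon | O[C@@H]([C@@H](C1OOCO1)OCOC)c1ccc(OCc2ccccc2)c(OCc2ccccc2)c1 | intermediate
13 | (1R,2R)-1-[3,4-bis(benzyloxy)phenyl]-2-(methoxymethoxy)propane-1,3-diol | O[C@@H]([C@@H](CO)OCOC)c1ccc(OCc2ccccc2)c(OCc2ccccc2)c1 | intermediate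
14 | (2R,3R)-3-[3,4-bis(benzyloxy)phenyl]-3-hydroxy-2-(methoxymethoxy)propyl 4-methylbenzenesulfonate | O[C@@H]([C@@H](COS(=O)(=O)c1ccc(C)cc1)OCOC)c1ccc(OCc2ccccc2)c(OCc2ccccc2)c1 | intermediate
15 | (2R,3R)-2-[3,4-bis(benzyloxy)phenyl]-3-(methoxymethoxy)oxetane (2,3-cis) | COCO[C@@H]1CO[C@@H]1c1ccc(OCc2ccccc2)c(OCc2ccccc2)c1 | intermediate
16 | [4,6-bis(benzyloxy)-3-bromo-2-fluorophenyl]lithium | [Li]c1c(F)c(Br)c(OCc2ccccc2)cc1OCc1ccccc1 | intermediate
17 | lithium (1R,2R)-3-[4,6-bis(benzyloxy)-3-bromo-2-fluorophenyl]-1-[3,4-bis(benzyloxy)phenyl]-2-(methoxymethoxy)propan-1-olate | [Li]O[C@@H]([C@@H](Cc1c(F)c(Br)c(OCc2ccccc2)cc1OCc1ccccc1)OCOC)c1ccc(OCc2ccccc2)c(OCc2ccccc2)c1 | intermediate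
18 | (2R,3R)-5,7-bis(benzyloxy)-2-[3,4-bis(benzyloxy)phenyl]-8-bromo-3-(methoxymethoxy)chromane | COCO[C@@H]1Cc2c(OCc3ccccc3)cc(OCc3ccccc3)c(Br)c2O[C@@H]1c1ccc(OCc2ccccc2)c(OCc2ccccc2)c1 | intermediate
19 | (2R,3R)-5,7-bis(benzyloxy)-2-[3,4-bis(benzyloxy)phenyl]-8-bromochroman-3-ol | O[C@@H]1Cc2c(OCc3ccccc3)cc(OCc3ccccc3)c(Br)c2O[C@@H]1c1ccc(OCc2ccccc2)c(OCc2ccccc2)c1 | intermediate
20 | (−)-epicatechin, (2R,3R) | O[C@@H]1Cc2c(O)cc(O)cc2O[C@@H]1c1ccc(O)c(O)c1 | starting material
21 | 5,7,3',4'-tetra-O-benzyl-(−)-epicatechin | O[C@@H]1Cc2c(OCc3ccccc3)cc(OCc3ccccc3)cc2O[C@@H]1c1ccc(OCc2ccccc2)c(OCc2ccccc2)c1 | intermediate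
22 | (2R,3R,4S)-5,7-bis(benzyloxy)-2-[3,4-bis(benzyloxy)phenyl]-4-(2-ethoxyethoxy)chroman-3-ol | O[C@@H]1[C@@H](OCCOCC)c2c(OCc3ccccc3)cc(OCc3ccccc3)cc2O[C@@H]1c1ccc(OCc2ccccc2)c(OCc2ccccc2)c1 | intermediate
23 | (2R,3R,4S)-5,7-bis(benzyloxy)-2-[3,4-bis(benzyloxy)phenyl]-6,8-dibromo-4-(2-ethoxyethoxy)chroman-3-ol | O[C@@H]1[C@@H](OCCOCC)c2c(OCc3ccccc3)c(Br)c(OCc3ccccc3)c(Br)c2O[C@@H]1c1ccc(OCc2ccccc2)c(OCc2ccccc2)c1 | intermediate
24 | 5,7,3',4'-tetra-O-benzyl-6,8-dibromo-(−)-epicatechin-(4β→6)-5,7,3',4'-tetra-O-benzyl-8-bromo-(−)-epicatechin | O[C@@H]1[C@@H](c2c(OCc3ccccc3)c(Br)c3c(c2OCc2ccccc2)C[C@@H](O)[C@@H](c2ccc(OCc4ccccc4)c(OCc4ccccc4)c2)O3)c2c(OCc3ccccc3)c(Br)c(OCc3ccccc3)c(Br)c2O[C@@H]1c1ccc(OCc2ccccc2)c(OCc2ccccc2)c1 | intermediate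
25 | 3,4,5-tris(benzyloxy)benzoic acid | O=C(O)c1cc(OCc2ccccc2)c(OCc2ccccc2)c(OCc2ccccc2)c1 | starting material
26 | 3,3'-bis-O-[3,4,5-tris(benzyloxy)benzoyl] derivative of 24 | O=C(O[C@@H]1[C@@H](c2c(OCc3ccccc3)c(Br)c3c(c2OCc2ccccc2)C[C@@H](OC(=O)c2cc(OCc4ccccc4)c(OCc4ccccc4)c(OCc4ccccc4)c2)[C@@H](c2ccc(OCc4ccccc4)c(OCc4ccccc4)c2)O3)c2c(OCc3ccccc3)c(Br)c(OCc3ccccc3)c(Br)c2O[C@@H]1c1ccc(OCc2ccccc2)c(OCc2ccccc2)c1)c1cc(OCc2ccccc2)c(OCc2ccccc2)c(OCc2ccccc2)c1 | intermediate
27 | procyanidin B-5 3,3'-di-O-gallate | O=C(O[C@@H]1[C@@H](c2c(O)cc3c(c2O)C[C@@H](OC(=O)c2cc(O)c(O)c(O)c2)[C@@H](c2ccc(O)c(O)c2)O3)c2c(O)cc(O)cc2O[C@@H]1c1ccc(O)c(O)c1)c1cc(O)c(O)c(O)c1 | target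

**Step count and risks**
Total step count: 15. Longest linear sequence: 10 steps (steps 3, 4, 5, 6, 7, 8, 9, 13, 14, 15).

Steps most likely to fail:

Step 8. The Lewis acid-activated oxetane may ionize at its benzylic C2–O bond (electron-rich aryl group) and fragment or be attacked at C2 before the SN2 opening at CH2 takes place, and the alkoxide may be released too slowly from boron for the SNAr closure. The fallback uses known chemistry without a Lewis acid and sets out from tosylate 14 and dibromide 3. Silylation of 14 (Et3SiOTf, 2,6-lutidine) gives (2R,3R)-3-[3,4-bis(benzyloxy)phenyl]-2-(methoxymethoxy)-3-(triethylsilyloxy)propyl 4-methylbenzenesulfonate F1. Bromine–magnesium exchange on 3 (i-PrMgCl·LiCl, THF, −15 °C) gives [4,6-bis(benzyloxy)-3-bromo-2-fluorophenyl]magnesium chloride F2. Copper-catalysed Grignard–tosylate coupling of F2 with F1 (Li2CuCl4 cat., THF) should give the open-chain silyl ether {(1R,2R)-3-[4,6-bis(benzyloxy)-3-bromo-2-fluorophenyl]-1-[3,4-bis(benzyloxy)phenyl]-2-(methoxymethoxy)propoxy}triethylsilane F3. Desilylation (Bu4NF) gives (1R,2R)-3-[4,6-bis(benzyloxy)-3-bromo-2-fluorophenyl]-1-[3,4-bis(benzyloxy)phenyl]-2-(methoxymethoxy)propan-1-ol F4, and KOt-Bu in THF/DMF closes ring C by intramolecular SNAr. The fallback comes back to the route at 18.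

Step 13. Carbon–carbon bond formation at C6, which is flanked by two benzyloxy groups and deactivated by the bromine at C8, may be slower than decay of the cation by elimination or by reversible ether formation with the free hydroxyls. The fallback changes the order of events and the nature of the electrophile and sets out from 19 and 23. Each is first esterified with 25 (DCC, 4-(dimethylamino)pyridine) to give the 3-O-[3,4,5-tris(benzyloxy)benzoyl] ester of 19 F5 and the 3-O-[3,4,5-tris(benzyloxy)benzoyl] ester of 23 F6. Ionization of F6 (Me3SiOTf) then gives an acyloxy-bridged cation (neighbouring-group participation) that has no free hydroxyl partner, resists elimination and is opened at C4 from the β face by C6 of F5. The fallback comes back to the route at 26 and skips 24.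

Step 7. The γ-tosyloxy alkoxide may undergo Grob fragmentation to the aryl aldehyde and an enol ether instead of closing the strained four-membered ring. The fallback avoids the free alkoxide and sets out from diol 13: Mitsunobu cyclodehydration (PPh3, diisopropyl azodicarboxylate, toluene) activates the primary hydroxyl as the oxyphosphonium ion, which is displaced by the neutral benzylic hydroxyl. It comes back to the route at 15, skips 14 and makes no new compound (F0).

**Further compounds**
F1 | step 8 | (2R,3R)-3-[3,4-bis(benzyloxy)phenyl]-2-(methoxymethoxy)-3-(triethylsilyloxy)propyl 4-methylbenzenesulfonate | CC[Si](CC)(CC)O[C@@H]([C@@H](COS(=O)(=O)c1ccc(C)cc1)OCOC)c1ccc(OCc2ccccc2)c(OCc2ccccc2)c1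
F2 | step 8 | [4,6-bis(benzyloxy)-3-bromo-2-fluorophenyl]magnesium chloride | Cl[Mg]c1c(F)c(Br)c(OCc2ccccc2)cc1OCc1ccccc1
F3 | step 8 | {(1R,2R)-3-[4,6-bis(benzyloxy)-3-bromo-2-fluorophenyl]-1-[3,4-bis(benzyloxy)phenyl]-2-(methoxymethoxy)propoxy}triethylsilane | CC[Si](CC)(CC)O[C@@H]([C@@H](Cc1c(F)c(Br)c(OCc2ccccc2)cc1OCc1ccccc1)OCOC)c1ccc(OCc2ccccc2)c(OCc2ccccc2)c1
F4 | step 8 | (1R,2R)-3-[4,6-bis(benzyloxy)-3-bromo-2-fluorophenyl]-1-[3,4-bis(benzyloxy)phenyl]-2-(methoxymethoxy)propan-1-ol | O[C@@H]([C@@H](Cc1c(F)c(Br)c(OCc2ccccc2)cc1OCc1ccccc1)OCOC)c1ccc(OCc2ccccc2)c(OCc2ccccc2)c1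
F5 | step 13 | 3-O-[3,4,5-tris(benzyloxy)benzoyl] ester of 19 | O=C(O[C@@H]1Cc2c(OCc3ccccc3)cc(OCc3ccccc3)c(Br)c2O[C@@H]1c1ccc(OCc2ccccc2)c(OCc2ccccc2)c1)c1cc(OCc2ccccc2)c(OCc2ccccc2)c(OCc2ccccc2)c1
F6 | step 13 | 3-O-[3,4,5-tris(benzyloxy)benzoyl] ester of 23 | O=C(O[C@@H]1[C@@H](OCCOCC)c2c(OCc3ccccc3)c(Br)c(OCc3ccccc3)c(Br)c2O[C@@H]1c1ccc(OCc2ccccc2)c(OCc2ccccc2)c1)c1cc(OCc2ccccc2)c(OCc2ccccc2)c(OCc2ccccc2)c1
F0 | step 7 | none | none
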